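## Structural features

Prinsepiol is a C2-symmetric furofuran lignan: ring A (C1–C2–O3–C4–C5) and ring B (C5–C6–O7–C8–C1) are two oxolanes cis-fused through the C1–C5 bond to a 3,7-dioxabicyclo[3.3.0]octane, and each carries a 4-hydroxy-3-methoxyphenyl group on its benzylic ether carbon (C2, C6). Four stereocentres stand in a row, C2–C1–C5–C6 (2R,1S,5S,6R): the inner two are adjacent, fully substituted tertiary carbinols, and each outer one is a benzylic methine whose aryl group is cis to the hydroxyl on the neighbouring bridgehead. The fragile parts are the electron-rich p-hydroxybenzylic C–O bonds (ionisation under acid with epimerisation at C2/C6 or ring opening, and hydrogenolysis), the oxidisable free phenols and the vicinal ditertiary diol. The real difficulty is the pair of contiguous tetrasubstituted C–O stereocentres C1/C5 in one absolute sense and their relay to C2/C6; closing the rings is easy once these four centres exist. C1 and C5 each carry an oxygen, an aroyl-level carbon (C2 or C6) and a CH2O carbon (C8 or C4), so the chain C2–C1–C5–C6 is a tartaric acid skeleton in which both carbinol C–H bonds are replaced by CH2O groups. The key step uses this: the two C–H bonds of an L-tartrate-derived trans-dioxolane diketone are exchanged one after the other for the C1–C8 and C5–C4 bonds, and the stereocentre left untouched in each deprotonation relays the configuration. The twofold axis lets every operation run at both ends at once.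

## Logic of the disconnections

**15 ⇒ 14 ⇒ 13.** Only heteroatom bonds are cut: the two aryl O–Si bonds (15 to 14) and the two ketal C–O bonds that tie O1 to O5 (14 to 13). This stores the phenols and the ditertiary diol in forms that survive base, hydride and hydrogen, at no cost in skeleton. The demand is that ketal and silicon are removed without ionising the benzylic C2–O3 and C6–O7 bonds, so the acid step comes first, while the arenes are still silylated.

**13 ⇒ 12 ⇒ 11.** The ring bonds O3–C4 and O7–C8 are cut, then the C2–H and C6–H bonds. The ethers are cut on their CH2 side so that the benzylic oxygen is the nucleophile and a primary carbon the electrophile; the benzylic centres are never substitution centres and keep the configuration given by the reduction. Both oxolane rings and two stereocentres disappear, leaving an acyclic C2-symmetric diketone. The demands are hydride addition anti to the ring C–O bond (non-chelating reagent) and closure of the five-membered ring onto the sulfonate of the neighbouring ring carbon, not the four-membered ring onto the geminal CH2.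

**11 ⇒ 10 ⇒ 9.** Only O–S and O–CH2Ph bonds are cut. The oxygen substituent brought in by the alkylation must first resist strong base and then become a leaving group; sulfonylating before the reduction means no primary/secondary hydroxyl discrimination is ever needed. The skeleton is unchanged. The demands are benzyl ether cleavage without reduction of the aryl ketones, and sulfonylation of neopentyl-type alcohols that can hide as hemiketals.

**9 ⇒ 6 + 7.** The C1–C8 and C5–C4 bonds are cut, which calls for two molecules of 7; this is the strategic cut. It uncovers the tartaric acid skeleton and trades two contiguous tetrasubstituted stereocentres for two tertiary C–H centres of chiral-pool origin. The demands are alkylation on carbon, on the face that restores the trans-diacyl arrangement, one carbon at a time, without β-elimination.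

**6 ⇒ 4 + 5; 5 ⇒ 2 ⇒ 1.** The two aryl–carbonyl C–C bonds are cut (two molecules of 5 per molecule of 4), then the C–Mg bond and the aryl O–Si bond. Ketone-level aroyl groups are what the enolate chemistry and the later reduction need, and the cut gives a symmetrical four-carbon diacyl electrophile and a simple aryl nucleophile. The demands are single addition at each acyl group, no epimerisation α to the carbonyls, and a phenol mask that tolerates the organomagnesium reagent.

**4 ⇒ 3.** The two amide C–N bonds are cut back to the ester C–O bonds. The route ends at a cheap commercial compound that already holds C1, C5, their oxygens and the absolute configuration. The demand is aminolysis without epimerisation.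

## Other disconnections considered

**Alternative 1:** The cut removes C2–O3, C6–O7 and both carbinol C–O bonds, leading back to the (E,E)-dienediol bis(allyl ether) A1. In the forward step a Sharpless asymmetric epoxidation (Ti(OiPr)4, L-(+)-tartrate ester, tBuOOH) would epoxidise both allylic alcohol units, and each CH2OH would open the benzylic epoxide carbon of the other half (5-endo, inversion) to give the bis(allyl) ether A2.
- In its favour: the absolute configuration is reagent-controlled, so either enantiomer is open. Four stereocentres, four C–O bonds and both rings would form in one flask. The usual facial rule for the L-(+)-tartrate gives the 1S,5S carbinols, and backside opening of E-epoxides gives 2R,6R. A1 should be reachable in a few steps by double Stobbe-type condensation and hydride reduction, so the whole route would be roughly half as long as the chosen one. On step economy this alternative is the better plan.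
- Against it: the epoxides are those of electron-rich, conjugated styrenes in a medium containing tetravalent titanium and free alcohols. Premature or SN1-like opening would lose the inversion that defines C2/C6. If the first oxolane closes before the second alkene is epoxidised, that alkene is no longer part of a primary allylic alcohol and the second oxygen transfer leaves the reliable scope. Attack at the fully substituted epoxide carbon (4-exo) is a further leak.
- Comparison: this plan makes the tertiary carbinols by C–O bond formation on a finished carbon skeleton, whereas the chosen plan makes them by C–C bond formation on finished carbinols. It stakes all four centres on one cascade through acid-labile intermediates, whereas the chosen plan sets C1/C5, C2/C6 and the ring closure in separate steps that can each be corrected. On absolute control the two are equal in principle (catalyst against chiral pool).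

**Alternative 2:** The cut removes C1–C5 together with C2–O3 and C6–O7, leading back to ferulic acid A3. In the forward step one-electron oxidation (FeCl3 with O2, or laccase with O2) would couple two phenoxyl radicals at their β-carbons, and each acid would add to the quinone methide of the other half to give the bis-lactone A4.
- In its favour: one step from a bulk phenylpropanoid, without protecting groups, would build the entire carbon skeleton, both rings and the relative configuration of all four centres (cis fusion, aryl groups exo). In bonds formed per step this is better than anything in the chosen route.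
- Against it: an achiral oxidant gives the racemate, so the single enantiomer needs a resolution that discards at least half the material. Radical coupling also gives regioisomeric dimers. The oxidation levels are wrong twice. C1 and C5 carry hydrogen, and the lactone enolates needed for bridgehead hydroxylation have an acyloxy leaving group in the β-position (O3 or O7) and should ring-open by E1cB. C4 and C8 are carbonyls that must be reduced to CH2 without touching the benzylic C–O bonds.
- Comparison: it is the equal or the better of the chosen plan in step count to the bicyclic skeleton. It is weaker on exactly the defining features, the absolute configuration and the two tertiary carbinols, which the chosen plan holds from its first compound.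

**Alternative 3:** The cut removes both aryl–C bonds (C2–Ar, C6–Ar), leading back to the bis(lactol acetate) A5. In the forward step ionisation with BF3·OEt2 or Me3SiBr would give oxocarbenium ions at C2 and C6, and the diarylzinc A6 (Ar2Zn) would add to each, cis to the adjacent bridgehead oxygen, to give the fully silylated prinsepiol A7.
- In its favour: it uses the same tartrate chiral pool. The two CH2O groups would be introduced by double alkylation at the ester stage, where retentive alkylation of dioxolane enolates has direct precedent; on that point it is better founded than the chosen plan, which asks the same of a ketone enolate. The rings exist early, and the aryl groups arrive last, which is convergent. The convex face of the cis-fused bicycle and the usual preference for addition cis to a neighbouring alkoxy group in five-membered oxocarbenium ions both point to the required arrangement.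
- Against it: each oxocarbenium ion sits next to a crowded carbon bearing a silyloxy group and is inductively destabilised. Lewis acids strong enough to ionise it threaten the tertiary Me3Si ethers and can re-ionise the newly formed electron-rich benzylic C–O bond (epimerisation, ring opening). A6 must be prepared and transfers aryl groups sluggishly. Two C–C bonds and two stereocentres ride on one Lewis-acidic operation.
- Comparison: step count and source of chirality are equal. Precedent for the alkylation and convergence are better in the alternative. The chosen plan is safer at C2/C6, which it sets by hydride addition under Felkin–Anh control, and it closes the rings by substitution at a primary carbon, so no cation is ever generated at a benzylic position.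

Key step: step 4

Remark: the phenols are carried as triisopropylsilyl ethers (more resistant than tert-butyldimethylsilyl ethers to the enolate and alkoxide stages, same fluoride removal), and the commercial acetonide 3 of dimethyl L-tartrate is the starting point. The configurations of 6, 9 and 15 are mutually consistent (L-tartrate series, two retentive alkylations, 1S,2R,5S,6R). Steps 2, 3, 4 and 6 act at both ends of the C2-symmetric substrate and build two molar equivalents of the partner into the product; in steps 3 and 4 the partner is a numbered compound (2 by way of 5, and 7), and its second equivalent is entered on the reagents line.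

## Route

Step 1
Reactants: 1 4-bromo-2-methoxyphenol
Product: 2 (4-bromo-2-methoxyphenoxy)triisopropylsilane
Conditions: iPr3SiCl, imidazole, DMF, 0 °C → rt
Reagents that add atoms: chlorotriisopropylsilane, CC(C)[Si](Cl)(C(C)C)C(C)C
Why: Imidazole-assisted O-silylation masks the acidic phenol before the Grignard step; the bulky aryl silyl ether tolerates organomagnesium, silylamide and alkoxide reagents and is removed by fluoride.

Step 2
Reactants: 3 dimethyl (4R,5R)-2,2-dimethyl-1,3-dioxolane-4,5-dicarboxylate
Product: 4 (4R,5R)-N4,N5-dimethoxy-N4,N5,2,2-tetramethyl-1,3-dioxolane-4,5-dicarboxamide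
Conditions: MeNH(OMe)·HCl (3 equiv), AlMe3 (3 equiv), CH2Cl2, 0 °C → rt
Reagents that add atoms: N,O-dimethylhydroxylamine hydrochloride (two equivalents are built in), CNOC.Cl
Why: Aminolysis of both esters by the aluminium amide formed in the flask (Weinreb amide synthesis); the stereocentres are not touched, and the amide later allows a single aryl addition per carbonyl.

Step 3
Reactants: 2 (4-bromo-2-methoxyphenoxy)triisopropylsilane; 4 (4R,5R)-N4,N5-dimethoxy-N4,N5,2,2-tetramethyl-1,3-dioxolane-4,5-dicarboxamide
Product: 6 (4R,5R)-4,5-bis[3-methoxy-4-(triisopropylsilyloxy)benzoyl]-2,2-dimethyl-1,3-dioxolane, via [3-methoxy-4-(triisopropylsilyloxy)phenyl]magnesium bromide 5 (not isolated)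
Conditions: 2 (2.6 equiv), Mg, I2 (cat.), THF, 40 °C; then 4 (1.0 equiv), THF, 0 °C → rt; aq. NH4Cl
Reagents that add atoms: (4-bromo-2-methoxyphenoxy)triisopropylsilane 2 (second equivalent; delivered as 5), COc1cc(Br)ccc1O[Si](C(C)C)(C(C)C)C(C)C
Why: Magnesium insertion into 2 gives the aryl Grignard reagent 5, and one molecule of 5 adds to each of the two N-methoxy-N-methylamide groups of 4, only once per carbonyl because the magnesium chelate survives until the quench (Weinreb ketone synthesis). The α-hydrogens therefore never meet the base at the ketone stage and the trans (4R,5R) centres are kept.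

Step 4
Reactants: 6 (4R,5R)-4,5-bis[3-methoxy-4-(triisopropylsilyloxy)benzoyl]-2,2-dimethyl-1,3-dioxolane; 7 benzyl chloromethyl ether
Product: 9 (4R,5R)-4,5-bis(benzyloxymethyl)-4,5-bis[3-methoxy-4-(triisopropylsilyloxy)benzoyl]-2,2-dimethyl-1,3-dioxolane, via mono(benzyloxymethyl) diketone 8 (not isolated)
Conditions: LiN(SiMe3)2 (1.05 equiv), THF, −78 °C; 7 (1.1 equiv), −78 → −40 °C; then LiN(SiMe3)2 (1.2 equiv), −78 °C; 7 (1.5 equiv), −78 → −30 °C
Reagents that add atoms: benzyl chloromethyl ether 7 (second equivalent; consumed in the alkylation of 8), ClCOCc1ccccc1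
Why: LiN(SiMe3)2 removes the C1–H next to one aroyl group to give a single tetrasubstituted lithium enolate, which is alkylated on carbon by one molecule of the α-chloro ether 7 (SN2 at an oxocarbenium-like CH2) to form C1–C8 in 8; a second deprotonation at C5 and alkylation by a second molecule of 7 form C5–C4. The closest known reaction type is the retentive α-alkylation of tartrate acetonide ester enolates, in which the untouched neighbouring stereocentre relays the configuration; here it is applied to the diaryl diketone. No ring is closed, so no mode of ring closure arises. The new centre C1 is controlled by C5: as C1 pyramidalises, the planar metal-enolate arm that becomes the aroyl group swings away from the C5 aroyl group (steric and dipole repulsion), so the small CH2 electrophile enters syn to that group and the trans-diacyl dioxolane is restored. The new centre C5 is then controlled in the same way by the quaternary C1 formed first, which gives the C2-symmetric (4R,5R) product. The step needs C- rather than O-alkylation, for which the lithium counter-ion in THF without dipolar cosolvent and the high reactivity of 7 are chosen. It needs one enolate at a time, which the stoichiometric, weakly basic silylamide secures because it should not form the achiral dienediolate, and it needs β-elimination to stay slow, which the ring secures by holding the C5–O bond near the nodal plane of the enolate. A wrong-face event in the first alkylation would be carried by the second into the enantiomeric series, so 9 should be recrystallised and its enantiomeric purity checked before use.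

Step 5
Reactants: 9 (4R,5R)-4,5-bis(benzyloxymethyl)-4,5-bis[3-methoxy-4-(triisopropylsilyloxy)benzoyl]-2,2-dimethyl-1,3-dioxolane
Product: 10 (4R,5R)-4,5-bis(hydroxymethyl)-4,5-bis[3-methoxy-4-(triisopropylsilyloxy)benzoyl]-2,2-dimethyl-1,3-dioxolane
Conditions: H2 (1 atm), Pd(OH)2/C, EtOAc, rt
Reagents that add atoms: none
Why: Catalytic hydrogenolysis of the two benzyl ethers; the hindered, donor-deactivated aryl ketones, the silyl ethers and the ketal should be spared under neutral conditions. 10 may sit partly as its cyclic hemiketals (CH2OH on C1 with the C6 carbonyl and the reverse), which is harmless for the next step.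

Step 6
Reactants: 10 (4R,5R)-4,5-bis(hydroxymethyl)-4,5-bis[3-methoxy-4-(triisopropylsilyloxy)benzoyl]-2,2-dimethyl-1,3-dioxolane
Product: 11 (4R,5R)-4,5-bis[3-methoxy-4-(triisopropylsilyloxy)benzoyl]-2,2-dimethyl-4,5-bis(tosyloxymethyl)-1,3-dioxolane
Conditions: TsCl (3 equiv), pyridine, DMAP (cat.), CH2Cl2, 0 °C → rt
Reagents that add atoms: p-toluenesulfonyl chloride (two equivalents are built in), Cc1ccc(cc1)S(Cl)(=O)=O
Why: O-Sulfonylation of the only free hydroxyls (primary), drained from any hemiketal through the open tautomer; the quaternary α-carbons rule out β-elimination of the β-sulfonyloxy ketones, and the weak base avoids retro-aldol loss of formaldehyde.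

Step 7
Reactants: 11 (4R,5R)-4,5-bis[3-methoxy-4-(triisopropylsilyloxy)benzoyl]-2,2-dimethyl-4,5-bis(tosyloxymethyl)-1,3-dioxolane
Product: 13 (1S,2R,5S,6R)-1,5-(isopropylidenedioxy)-2,6-bis[3-methoxy-4-(triisopropylsilyloxy)phenyl]-3,7-dioxabicyclo[3.3.0]octane, via diol bis(tosylate) 12 (not isolated)
Conditions: K[HB(s-Bu)3] (2.5 equiv), THF, −78 → −20 °C; then rt → 50 °C
Reagents that add atoms: none
Why: Hydride adds to each ketone antiperiplanar to the ring C–O bond and past the CH2OTs group (polar Felkin–Anh; the Cornforth arrangement predicts the same face, and the bulky potassium reagent disfavours chelation), which sets C2 and C6 as R with each aryl cis to the bridgehead oxygen. On warming, each potassium alkoxide displaces the tosylate on the neighbouring ring carbon (Williamson etherification, 5-exo-tet, faster than 4-exo-tet onto the geminal CH2) with retention at the carbinol carbon.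

Step 8
Reactants: 13 (1S,2R,5S,6R)-1,5-(isopropylidenedioxy)-2,6-bis[3-methoxy-4-(triisopropylsilyloxy)phenyl]-3,7-dioxabicyclo[3.3.0]octane
Product: 14 (1S,2R,5S,6R)-2,6-bis[3-methoxy-4-(triisopropylsilyloxy)phenyl]-3,7-dioxabicyclo[3.3.0]octane-1,5-diol
Conditions: CF3CO2H/H2O (9:1), 0 °C
Reagents that add atoms: none
Why: Acid-catalysed ketal hydrolysis through the 2-oxy-2-propyl cation; the silylated arenes are poorer donors than free phenols and the bridgehead oxygens withdraw inductively, so ionisation of the benzylic C–O bonds should stay slow at 0 °C.

Step 9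
Reactants: 14 (1S,2R,5S,6R)-2,6-bis[3-methoxy-4-(triisopropylsilyloxy)phenyl]-3,7-dioxabicyclo[3.3.0]octane-1,5-diol
Product: 15 prinsepiol
Conditions: Bu4NF, AcOH, THF, 0 °C
Reagents that add atoms: none
Why: Fluoride cleaves both aryl O–Si bonds (strong Si–F bond); the AcOH buffer keeps the phenols protonated so that no quinone methide chemistry starts at C2/C6.

## Compound list

1 | 4-bromo-2-methoxyphenol | COc1cc(Br)ccc1O | starting material
2 | (4-bromo-2-methoxyphenoxy)triisopropylsilane | COc1cc(Br)ccc1O[Si](C(C)C)(C(C)C)C(C)C | intermediate
3 | dimethyl (4R,5R)-2,2-dimethyl-1,3-dioxolane-4,5-dicarboxylate (dimethyl 2,3-O-isopropylidene-L-tartrate) | COC(=O)[C@@H]1OC(C)(C)O[C@H]1C(=O)OC | starting material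
4 | (4R,5R)-N4,N5-dimethoxy-N4,N5,2,2-tetramethyl-1,3-dioxolane-4,5-dicarboxamide | CON(C)C(=O)[C@@H]1OC(C)(C)O[C@H]1C(=O)N(C)OC | intermediate
5 | [3-methoxy-4-(triisopropylsilyloxy)phenyl]magnesium bromide | COc1cc([Mg]Br)ccc1O[Si](C(C)C)(C(C)C)C(C)C | intermediate
6 | (4R,5R)-4,5-bis[3-methoxy-4-(triisopropylsilyloxy)benzoyl]-2,2-dimethyl-1,3-dioxolane | O=C(c1ccc(O[Si](C(C)C)(C(C)C)C(C)C)c(OC)c1)[C@@H]2OC(C)(C)O[C@H]2C(=O)c3ccc(O[Si](C(C)C)(C(C)C)C(C)C)c(OC)c3 | intermediate
7 | benzyl chloromethyl ether | ClCOCc1ccccc1 | starting material
8 | (4R,5R)-4-(benzyloxymethyl)-4,5-bis[3-methoxy-4-(triisopropylsilyloxy)benzoyl]-2,2-dimethyl-1,3-dioxolane | O=C(c1ccc(O[Si](C(C)C)(C(C)C)C(C)C)c(OC)c1)[C@]2(COCc3ccccc3)OC(C)(C)O[C@H]2C(=O)c4ccc(O[Si](C(C)C)(C(C)C)C(C)C)c(OC)c4 | intermediate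
9 | (4R,5R)-4,5-bis(benzyloxymethyl)-4,5-bis[3-methoxy-4-(triisopropylsilyloxy)benzoyl]-2,2-dimethyl-1,3-dioxolane | O=C(c1ccc(O[Si](C(C)C)(C(C)C)C(C)C)c(OC)c1)[C@]2(COCc3ccccc3)OC(C)(C)O[C@@]2(COCc4ccccc4)C(=O)c5ccc(O[Si](C(C)C)(C(C)C)C(C)C)c(OC)c5 | intermediate
10 | (4R,5R)-4,5-bis(hydroxymethyl)-4,5-bis[3-methoxy-4-(triisopropylsilyloxy)benzoyl]-2,2-dimethyl-1,3-dioxolane (open form) | O=C(c1ccc(O[Si](C(C)C)(C(C)C)C(C)C)c(OC)c1)[C@]2(CO)OC(C)(C)O[C@@]2(CO)C(=O)c3ccc(O[Si](C(C)C)(C(C)C)C(C)C)c(OC)c3 | intermediate
11 | (4R,5R)-4,5-bis[3-methoxy-4-(triisopropylsilyloxy)benzoyl]-2,2-dimethyl-4,5-bis(tosyloxymethyl)-1,3-dioxolane | O=C(c1ccc(O[Si](C(C)C)(C(C)C)C(C)C)c(OC)c1)[C@]2(COS(=O)(=O)c3ccc(C)cc3)OC(C)(C)O[C@@]2(COS(=O)(=O)c4ccc(C)cc4)C(=O)c5ccc(O[Si](C(C)C)(C(C)C)C(C)C)c(OC)c5 | intermediate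
12 | (4S,5S)-4,5-bis{(R)-hydroxy[3-methoxy-4-(triisopropylsilyloxy)phenyl]methyl}-2,2-dimethyl-4,5-bis(tosyloxymethyl)-1,3-dioxolane (formed as its dipotassium alkoxide) | O[C@H](c1ccc(O[Si](C(C)C)(C(C)C)C(C)C)c(OC)c1)[C@]2(COS(=O)(=O)c3ccc(C)cc3)OC(C)(C)O[C@@]2(COS(=O)(=O)c4ccc(C)cc4)[C@H](O)c5ccc(O[Si](C(C)C)(C(C)C)C(C)C)c(OC)c5 | intermediate
13 | (1S,2R,5S,6R)-1,5-(isopropylidenedioxy)-2,6-bis[3-methoxy-4-(triisopropylsilyloxy)phenyl]-3,7-dioxabicyclo[3.3.0]octane | COc1cc([C@H]2OC[C@]3(OC(C)(C)O4)[C@@H](c5ccc(O[Si](C(C)C)(C(C)C)C(C)C)c(OC)c5)OC[C@]234)ccc1O[Si](C(C)C)(C(C)C)C(C)C | intermediate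
14 | (1S,2R,5S,6R)-2,6-bis[3-methoxy-4-(triisopropylsilyloxy)phenyl]-3,7-dioxabicyclo[3.3.0]octane-1,5-diol | COc1cc([C@H]2OC[C@]3(O)[C@@H](c4ccc(O[Si](C(C)C)(C(C)C)C(C)C)c(OC)c4)OC[C@]23O)ccc1O[Si](C(C)C)(C(C)C)C(C)C | intermediate
15 | prinsepiol, (1S,2R,5S,6R)-2,6-bis(4-hydroxy-3-methoxyphenyl)-3,7-dioxabicyclo[3.3.0]octane-1,5-diol | COc1cc([C@H]2OC[C@]3(O)[C@@H](c4ccc(O)c(OC)c4)OC[C@]23O)ccc1O | target

## Step count and least certain steps

Total step count: 9. Longest linear sequence: 8 steps (steps 2 to 9, from 3 to 15); step 1 is the side branch.

**Step 4 (key step).**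
- What may go wrong: O-alkylation of the crowded enolate by the hard α-chloro ether; facial leakage in the first alkylation, which the second alkylation would turn into loss of enantiomeric purity; proton exchange between enolate and ketone, or double deprotonation, which would scramble C1/C5; β-elimination that opens the dioxolane; and a sluggish second alkylation, because two vicinal tetrasubstituted centres are being built.
- Fallback: move the alkylation to the ester stage, where the retentive relay is established. It sets out from 3. LiN(iPr)2 in THF/DMPU at −78 °C and 7 would give dimethyl (4R,5R)-4-(benzyloxymethyl)-2,2-dimethyl-1,3-dioxolane-4,5-dicarboxylate F1, which is freed from its cis isomer by chromatography. A second round would give dimethyl (4R,5R)-4,5-bis(benzyloxymethyl)-2,2-dimethyl-1,3-dioxolane-4,5-dicarboxylate F2. MeNH(OMe)·HCl/AlMe3 at 40 °C would convert it to (4R,5R)-4,5-bis(benzyloxymethyl)-N4,N5-dimethoxy-N4,N5,2,2-tetramethyl-1,3-dioxolane-4,5-dicarboxamide F3. Addition of 5 comes back to the route at 9.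

**Step 7.**
- What may go wrong: poor facial selectivity in the hydride addition (a chelated or non-Felkin pathway would put the aryl groups trans to the bridgehead oxygens); incomplete reduction of the hindered ketones by the bulky hydride; attack of an alkoxide on its geminal CH2OTs (4-exo closure or Grob-type fragmentation); or attack of hydride at the sulfonate.
- Fallback: reverse the polarity of the ring closure so that C2/C6 are set during cyclisation and not by the hydride. It sets out from 10. NaBH4 in MeOH/THF at 0 °C would give (4S,5S)-4,5-bis{hydroxy[3-methoxy-4-(triisopropylsilyloxy)phenyl]methyl}-4,5-bis(hydroxymethyl)-2,2-dimethyl-1,3-dioxolane F4 as a mixture of carbinol epimers. Catalytic camphorsulfonic acid in dry CH2Cl2 would then let each primary hydroxyl capture the p-silyloxybenzylic cation of the neighbouring arm (SN1, five-membered ring). The aryl group is expected to settle trans to the CH2 of the other ring, that is cis to the bridgehead oxygen. This comes back at 13.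

**Step 5.**
- What may go wrong: hydrogenation of the aryl ketones, followed by benzylic hydrogenolysis, may compete with slow cleavage of the hindered neopentyl-type benzyl ethers; ring–chain tautomerism may complicate handling and slow the sulfonylation that follows.
- Fallback: change the order so that no ketone is present when hydrogen is used. It sets out from 9. K[HB(s-Bu)3] in THF at −78 °C would give (4S,5S)-4,5-bis(benzyloxymethyl)-4,5-bis{(R)-hydroxy[3-methoxy-4-(triisopropylsilyloxy)phenyl]methyl}-2,2-dimethyl-1,3-dioxolane F5. H2 over Pd/C in EtOAc would give (4S,5S)-4,5-bis{(R)-hydroxy[3-methoxy-4-(triisopropylsilyloxy)phenyl]methyl}-4,5-bis(hydroxymethyl)-2,2-dimethyl-1,3-dioxolane F6. Primary-selective tosylation (TsCl, pyridine, 0 °C) comes back to the route at 12, this time isolated, and NaH in THF closes it to 13.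

**Step 8.**
- What may go wrong: acid-promoted ionisation of the electron-rich benzylic C–O bonds (epimerisation at C2/C6 or ring opening) may compete with hydrolysis of a ketal that is hindered and inductively deactivated, or the hydrolysis may stall.
- Fallback: make the arenes poor donors for the acid step. It sets out from 13. Bu4NF/AcOH would give (1S,2R,5S,6R)-2,6-bis(4-hydroxy-3-methoxyphenyl)-1,5-(isopropylidenedioxy)-3,7-dioxabicyclo[3.3.0]octane F7. Ac2O/pyridine would give its 4′,4″-diacetate F8, whose acetoxy groups stabilise a benzylic cation far less. Aqueous CF3CO2H could then be applied more forcefully to give prinsepiol 4′,4″-diacetate F9. K2CO3 in MeOH at 0 °C comes back at 15.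

## Further compounds

F1 | step 4 | dimethyl (4R,5R)-4-(benzyloxymethyl)-2,2-dimethyl-1,3-dioxolane-4,5-dicarboxylate | COC(=O)[C@]1(COCc2ccccc2)OC(C)(C)O[C@H]1C(=O)OC
F2 | step 4 | dimethyl (4R,5R)-4,5-bis(benzyloxymethyl)-2,2-dimethyl-1,3-dioxolane-4,5-dicarboxylate | COC(=O)[C@]1(COCc2ccccc2)OC(C)(C)O[C@@]1(COCc3ccccc3)C(=O)OC
F3 | step 4 | (4R,5R)-4,5-bis(benzyloxymethyl)-N4,N5-dimethoxy-N4,N5,2,2-tetramethyl-1,3-dioxolane-4,5-dicarboxamide | CON(C)C(=O)[C@]1(COCc2ccccc2)OC(C)(C)O[C@@]1(COCc3ccccc3)C(=O)N(C)OC
F4 | step 7 | (4S,5S)-4,5-bis{hydroxy[3-methoxy-4-(triisopropylsilyloxy)phenyl]methyl}-4,5-bis(hydroxymethyl)-2,2-dimethyl-1,3-dioxolane, mixture of carbinol epimers | OC(c1ccc(O[Si](C(C)C)(C(C)C)C(C)C)c(OC)c1)[C@]2(CO)OC(C)(C)O[C@@]2(CO)C(O)c3ccc(O[Si](C(C)C)(C(C)C)C(C)C)c(OC)c3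
F5 | step 5 | (4S,5S)-4,5-bis(benzyloxymethyl)-4,5-bis{(R)-hydroxy[3-methoxy-4-(triisopropylsilyloxy)phenyl]methyl}-2,2-dimethyl-1,3-dioxolane | O[C@H](c1ccc(O[Si](C(C)C)(C(C)C)C(C)C)c(OC)c1)[C@]2(COCc3ccccc3)OC(C)(C)O[C@@]2(COCc4ccccc4)[C@H](O)c5ccc(O[Si](C(C)C)(C(C)C)C(C)C)c(OC)c5
F6 | step 5 | (4S,5S)-4,5-bis{(R)-hydroxy[3-methoxy-4-(triisopropylsilyloxy)phenyl]methyl}-4,5-bis(hydroxymethyl)-2,2-dimethyl-1,3-dioxolane | O[C@H](c1ccc(O[Si](C(C)C)(C(C)C)C(C)C)c(OC)c1)[C@]2(CO)OC(C)(C)O[C@@]2(CO)[C@H](O)c3ccc(O[Si](C(C)C)(C(C)C)C(C)C)c(OC)c3
F7 | step 8 | (1S,2R,5S,6R)-2,6-bis(4-hydroxy-3-methoxyphenyl)-1,5-(isopropylidenedioxy)-3,7-dioxabicyclo[3.3.0]octane | COc1cc([C@H]2OC[C@]3(OC(C)(C)O4)[C@@H](c5ccc(O)c(OC)c5)OC[C@]234)ccc1O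
F8 | step 8 | (1S,2R,5S,6R)-2,6-bis(4-acetoxy-3-methoxyphenyl)-1,5-(isopropylidenedioxy)-3,7-dioxabicyclo[3.3.0]octane | COc1cc([C@H]2OC[C@]3(OC(C)(C)O4)[C@@H](c5ccc(OC(C)=O)c(OC)c5)OC[C@]234)ccc1OC(C)=O
F9 | step 8 | prinsepiol 4′,4″-diacetate | COc1cc([C@H]2OC[C@]3(O)[C@@H](c4ccc(OC(C)=O)c(OC)c4)OC[C@]23O)ccc1OC(C)=O
A1 | alternative 1 | (2E,3E)-2,3-bis{[3-methoxy-4-(prop-2-enyloxy)phenyl]methylidene}butane-1,4-diol | OC/C(=C/c1ccc(OCC=C)c(OC)c1)/C(CO)=C\c2ccc(OCC=C)c(OC)c2
A2 | alternative 1 | prinsepiol bis(allyl) ether | COc1cc([C@H]2OC[C@]3(O)[C@@H](c4ccc(OCC=C)c(OC)c4)OC[C@]23O)ccc1OCC=C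
A3 | alternative 2 | ferulic acid | COc1cc(/C=C/C(=O)O)ccc1O
A4 | alternative 2 | 2,6-bis(4-hydroxy-3-methoxyphenyl)-3,7-dioxabicyclo[3.3.0]octane-4,8-dione (would form as the racemate; target-series enantiomer drawn) | COc1cc([C@H]2OC(=O)[C@@H]3[C@@H](c4ccc(O)c(OC)c4)OC(=O)[C@H]23)ccc1O
A5 | alternative 3 | 1,5-bis(trimethylsilyloxy)-3,7-dioxabicyclo[3.3.0]octane-2,6-diyl diacetate (anomeric mixture) | CC(=O)OC2OC[C@]3(O[Si](C)(C)C)C(OC(C)=O)OC[C@]23O[Si](C)(C)C
A6 | alternative 3 | bis[4-(tert-butyldimethylsilyloxy)-3-methoxyphenyl]zinc | COc1cc([Zn]c2ccc(O[Si](C)(C)C(C)(C)C)c(OC)c2)ccc1O[Si](C)(C)C(C)(C)C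
A7 | alternative 3 | prinsepiol 1,5-bis(trimethylsilyl) 4′,4″-bis(tert-butyldimethylsilyl) ether | COc1cc([C@H]2OC[C@]3(O[Si](C)(C)C)[C@@H](c4ccc(O[Si](C)(C)C(C)(C)C)c(OC)c4)OC[C@]23O[Si](C)(C)C)ccc1O[Si](C)(C)C(C)(C)C
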